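Remark on the chemistry: germacrane numbering is used throughout (ring C1–C10, lactone C11–C13, ester carbon C14, methyl C15). The double-bond marks of the SMILES are read as 4Z and 1(10)E, so both ring alkenes are cis with respect to the ring.

## Structural features

The target is a cis,cis-germacranolide. A ten-membered carbocycle (C1–C10) is trans-fused along C6–C7 to an α-methylene-γ-butyrolactone (O6–C6–C7–C11–C12, exocyclic C13). Both ring alkenes are ring-cis and are joined by C2H2–C3H2 into a 1,5-diene: C4=C5 is Z and carries methyl C15, and C1=C10 is E by CIP only because C10 carries C14. Four stereocentres stand in a row, C6 (R), C7 (S), C8 (S) and C9 (R). O6 is trans to C11, while C11, O8 and O9 lie on one face (8,9-erythro). O8 carries (2S,3S)-2,3-epoxy-2-methylbutanoate and O9 carries syn-(2R,3S)-3-hydroxy-2-methylbutanoate, so two neighbouring secondary alcohols must be told apart. The fragile groups are the exocyclic Michael acceptor, the epoxide, the β-hydroxy ester, the allylic C6–O bond, the vicinal esters (acyl migration) and O9, which is β to C14 and is lost from any C10 enolate or C2 dienolate. The real difficulty is to close the strained ring while fixing the trisubstituted C1=C10 next to O9 and the C6–C9 tetrad. The key step exploits the unit C9(O)–C10(C14O2Me)=C1H. C14 is exocyclic on ring atom C10 and C1 is a CH, which is the retron of an alkoxyalkyne–carbonyl metathesis (C10≡C14–OMe plus a C1 carbonyl carbon).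

## Logic of the disconnections

**43 ⇒ 42 ⇒ 34 + 40.** The bonds cut are the side-chain O–Si bond and the acyl C–O bond at O9. The most fragile acyl group comes last, so it never meets base or Lewis acid. The gain is one chiral acid and a ring alcohol. The forward step must acylate next to an ester without migration, and the silyl group must leave under mild acid.

**34 ⇒ 33 ⇒ 27 + 31.** The bonds cut are O9–Si and the acyl C–O bond at O8. The two alcohols are told apart by two silyl groups of different lability. The gain is that the epoxide is absent from the Lewis-acid step. The forward step needs a hindered esterification.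

**27 ⇒ 26 ⇒ 23 (key).** The bonds cut are C1=C10 (σ and π) and the C14=O π bond. The ester oxygen returns to C1 as an acetal oxygen and C10–C14 becomes a triple bond. Ring, alkene geometry and ester then all come from one seco chain that hangs on the lactone. In addition, C10, C14 and OMe collapse to one C2 reagent. The forward step must ionise the acetal selectively and needs high dilution.

**23 ⇒ 22.** The bond cut is C11=C13. The phosphonate masks the Michael acceptor during the organolithium step. The forward step needs only mild base.

**22 ⇒ 21 ⇒ 18 + 19.** The bond cut is C9–C10. This sets C9 by 1,2-induction from C8. The gain is an aldehyde and a commercial C2 unit. The forward step must proceed without chelation.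

**18 ⇒ 17 ⇒ 16 ⇒ 15.** The bond cut is C7–C11, which opens the lactone ring. C7 arises by stereospecific inversion at an epoxide carbon, and O8 is set free at the same time. The gain is an acyclic epoxy ester. The forward step needs proximal (5-exo) attack.

**15 ⇒ 13 + 14, and 13 ⇒ 12.** The bonds cut are the acyl C–O bond at O6 and the two epoxide C–O bonds. One catalytic asymmetric event selects C6 and creates C7 and C8. The gain is a racemic, achirally made dienol. The forward step must discriminate between the two alkenes that flank C6.

**12 ⇒ 7 + 9, 7 ⇒ 6 ⇒ 3 + 4, and 3 ⇒ 1.** The bonds cut are C6–C7 and C3–C4. The Z-alkene is bought as a stereodefined alkenyl iodide, and C1 travels as the acetal that the key step needs. The gain is a set of C3 and C4 commodity chemicals. The coupling must retain the alkene geometry.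

**31 ⇒ 30 ⇒ 29 ⇒ 28, and 40 ⇒ 39 ⇒ 38 ⇒ 35 + 36.** The cuts are the epoxide oxygen in the first case and the C2′–C3′ aldol bond in the second. Both acids come from reagent-controlled standard reactions.

## Other disconnections considered

**Alternative 1:** (the first that comes to mind) Cut C6–C7 and close the ring and the lactone by an intramolecular Barbier or Nozaki–Hiyama–Kishi allylation of the bromo-enal A1.
- A1 must already hold the C9-oxy enoate, which is sensitive to elimination, together with a neral-type enal that can isomerise.
- Its (Z)-2-(bromomethyl)enoate favours the syn adduct, that is the cis-lactone, in a closed transition state.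
- C6 and C7 would therefore depend only on macrocyclic strain, with no independent handle.
- The chosen plan fixes C6–C8 by stereospecific events before the ring exists, and it makes the enoate in the closure itself.

**Alternative 2:** Cut C4=C5 and close the ring by ring-closing metathesis of the tetraene A2.
- The step must form a trisubstituted alkene in a medium ring from a 1,1-disubstituted olefin.
- It would have to do so beside two acrylate-type methylene or alkene units that compete for the carbene, and under reversible conditions that favour dimers.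
- The C1=C10 enoate with its allylic O9 still has to be made beforehand by a separate stereoselective olefination, so steps are added rather than saved.

**Alternative 3:** Cut C2–C3 and re-join C5–C10: an anionic oxy-Cope ring expansion of the divinylcyclohexanol A3, followed by enol triflate formation and carbonylation.
- In the chair transition state the ring bonds C5–C6 and C10–C9 sit equatorial and give ring-trans alkenes.
- A cis,cis-1,5-diene would need both bonds axial, which a six-membered ring cannot allow, so C4=C5 comes out with the wrong geometry.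
- A3 also carries six ring stereocentres against the four of the target.

Key step: step 14

## Steps

Step 1
Reactants: 1 but-2-yn-1-ol
Product: 3 (Z)-3-iodobut-2-en-1-ol, via cyclic alkenylalanate 2 (not isolated)
Conditions: NaAlH2(OCH2CH2OMe)2, THF, 0 °C to rt; EtOAc; I2, −78 °C
Reagents that add atoms: iodine, [I][I]
Why: Hydroxyl-directed trans-hydroalumination gives the five-membered alanate 2 with aluminium on the later C4, and iodinolysis with retention places iodine cis to CH2OH, which is the ring-cis C4=C5 geometry.

Step 2
Reactants: 4 3,3-dimethoxyprop-1-ene (acrolein dimethyl acetal); 3 (Z)-3-iodobut-2-en-1-ol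
Product: 6 (Z)-6,6-dimethoxy-3-methylhex-2-en-1-ol, via B-alkyl-9-BBN 5 (not isolated)
Conditions: 9-BBN-H, THF, 0 °C to rt; then 3, PdCl2(dppf), AsPh3, Cs2CO3, DMF–H2O, rt
Reagents that add atoms: none
Why: Anti-Markovnikov hydroboration and B-alkyl Suzuki–Miyaura coupling form C3–C4 with retention of the alkene geometry, and the acetal and the free alcohol are inert.

Step 3
Reactants: 6 (Z)-6,6-dimethoxy-3-methylhex-2-en-1-ol
Product: 7 (Z)-6,6-dimethoxy-3-methylhex-2-enal
Conditions: MnO2, CH2Cl2, rt
Reagents that add atoms: none
Why: Neutral allylic oxidation should keep the acetal and should not isomerise the Z-enal.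

Step 4
Reactants: 8 prop-2-yn-1-ol
Product: 9 triethyl(prop-2-yn-1-yloxy)silane
Conditions: Et3SiCl, imidazole, CH2Cl2, 0 °C
Reagents that add atoms: chlorotriethylsilane, CC[Si](Cl)(CC)CC
Why: Standard silylation puts on a primary triethylsilyl ether, chosen because it can later be oxidised directly to the aldehyde.

Step 5
Reactants: 9 triethyl(prop-2-yn-1-yloxy)silane; 7 (Z)-6,6-dimethoxy-3-methylhex-2-enal
Product: 12 racemic (2E,5Z)-9,9-dimethoxy-6-methyl-1-(triethylsilyloxy)nona-2,5-dien-4-ol, via alkenylzirconocene chloride 10 (not isolated), via alkenyl(methyl)zinc 11 (not isolated)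
Conditions: Cp2Zr(H)Cl, CH2Cl2, rt; Me2Zn, toluene, −65 °C; 7, 0 °C
Reagents that add atoms: none
Why: Syn-hydrozirconation puts the metal on the terminal carbon (E), and zirconium-to-zinc exchange gives an alkenylzinc that adds 1,2 to the enal and forms C6–C7, with C6 left racemic on purpose.

Step 6
Reactants: 12 racemic dienol
Product: 13 (1R,2Z)-6,6-dimethoxy-3-methyl-1-[(2R,3R)-3-(triethylsilyloxymethyl)oxiran-2-yl]hex-2-en-1-ol (6R,7R,8R in germacrane numbering)
Conditions: Ti(OiPr)4, D-(−)-DIPT, t-BuOOH (0.5 equiv), 4 Å sieves, CH2Cl2, −20 °C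
Reagents that add atoms: tert-butyl hydroperoxide, CC(C)(C)OO
Why: In the Sharpless kinetic resolution with D-(−)-tartrate, the (S)-enantiomer of 12 is the fast one and gives the erythro trans-epoxide at the E-alkene, so C6 is selected and C7 and C8 are created in one event; in this enantiomer the other alkene sits in the slow position and is also a Z-substituted, poor substrate.

Step 7
Reactants: 13 epoxy alcohol; 14 diethylphosphonoacetic acid
Product: 15 diethylphosphonoacetate ester of 13 (acyl group on O6)
Conditions: DCC, DMAP (cat.), CH2Cl2, 0 °C to rt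
Reagents that add atoms: none
Why: Steglich esterification under neutral conditions leaves the epoxide, the acetal and the silyl ether untouched and tethers C11 and C12 to O6.

Step 8
Reactants: 15 epoxy phosphonoacetate
Product: 16 α-(diethoxyphosphoryl)-γ-butyrolactone with trans C6/C7 substituents, free 8-OH and primary 9-OTES (C11 epimers)
Conditions: NaH, THF–DMF, 0 to 50 °C; aq NH4Cl
Reagents that add atoms: none
Why: This is an intramolecular alkylation of the stabilised phosphonate carbanion by the epoxide: backside 5-exo-tet attack at the nearer carbon forms C7–C11 with inversion at C7 and retention at C8, distal 6-endo attack is slowed by the inductive effect of O9, and the trans-lactone is also the more stable of the two possible γ-lactones.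

Step 9
Reactants: 16 hydroxy lactone
Product: 17 8,9-bis(triethylsilyl) ether of 16
Conditions: Et3SiCl, imidazole, CH2Cl2, 0 °C
Reagents that add atoms: chlorotriethylsilane, CC[Si](Cl)(CC)CC
Why: Standard silylation; the labile group on O8 is the one that has to leave first in the endgame.

Step 10
Reactants: 17 bis-silyl ether
Product: 18 C9 aldehyde (8-OTES, phosphono lactone, C1 acetal)
Conditions: (COCl)2, DMSO, CH2Cl2, −78 to −40 °C; Et3N
Reagents that add atoms: none
Why: In this Swern oxidation, activated DMSO attacks the unhindered primary triethylsilyl ether, which is desilylated and oxidised in one pot, while the secondary silyl ether and the acetal stay.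

Step 11
Reactants: 19 2-chloro-1,1-dimethoxyethane; 18 C9 aldehyde
Product: 21 8,9-anti propargylic alcohol that carries the methoxyalkyne C10≡C14–OMe, via lithium methoxyacetylide 20 (not isolated)
Conditions: 19, LiN(iPr)2 (3 equiv per 19), THF, −78 to 0 °C; 18, −78 °C; AcOH, −78 °C
Reagents that add atoms: none
Why: Double elimination and metalation of 19 give 20, which adds to the aldehyde under polar Felkin–Anh control (attack anti to the C8 silyloxy group, no chelation) to set C9; the first equivalent merely deprotonates the phosphonate, which shields the lactone.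

Step 12
Reactants: 21 propargylic alcohol
Product: 22 9-O-TBS ether of 21
Conditions: t-BuMe2SiCl, imidazole, DMF, rt
Reagents that add atoms: tert-butylchlorodimethylsilane, CC(C)(C)[Si](C)(C)Cl
Why: Basic silylation is tolerated by the acid-labile ynol ether, the silyloxy group is a poor leaving group at the propargylic C9, and it is more robust than the O8 group.

Step 13
Reactants: 22 phosphono lactone
Product: 23 α-methylene lactone seco precursor (C1 dimethyl acetal, 8-OTES, 9-OTBS, methoxyalkyne)
Conditions: K2CO3, aq HCHO, THF, 0 °C to rt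
Reagents that add atoms: formaldehyde, C=O
Why: Horner–Wadsworth–Emmons methylenation installs C13 under mild base, which the ynol ether, the acetal and the silyl ethers tolerate.

Step 14
Reactants: 23 seco precursor
Product: 26 ten-membered methyl ester (8-OTES, 9-OTBS, 4Z, ring-cis C1=C10), via oxocarbenium ion 24 (not isolated), via oxetenium ion 25 (not isolated)
Conditions: Sc(OTf)3 (cat.), MeCN–CH2Cl2, slow addition to 1 mM, −20 °C to rt
Reagents that add atoms: none
Why: Proposed new method: Sc(OTf)3 ionises the acetal to 24, the polarised methoxyalkyne attacks C1 through its β-carbon C10 and closes the ten-membered ring, and the alkoxyketenium carbon C14 is captured by the C1 methoxy oxygen, a stepwise (2+2) cycloaddition that gives 25. Conrotatory 4π opening of 25 breaks C1–O and makes C1=C10 and C14=O, and methoxide takes the O-methyl group, so ring, alkene and methyl ester arise in one operation with loss of dimethyl ether only. The closest known reaction type is the Lewis-acid-catalysed ring-closing ynol ether–acetal (alkyne–carbonyl) metathesis, which is known for five- to seven-membered cycloalkene carboxylates but not for a medium ring, hence the label. As to the mode of closure, the carbocycle closes by attack of an sp carbon on a tethered oxocarbenium carbon (only C10 enters the ring, so no bent alkyne is needed), and the four-membered ring closes by O–C14 bonding. No stereocentre is created; the geometry is secured twice, by outward rotation of the alkyl carbon C2 in the opening of 25 and by the seven-atom tether between C2 and C9, and both place C2 cis to C9 and trans to the ester. Chemoselectivity rests on the acetal being the most easily ionised group (silyloxy is a poor leaving group at C9, and the acylated C6–O is deactivated), on the 5-endo geometry that disfavours a Prins reaction of 24 with C4=C5, and on high dilution against dimerisation. The Z-alkene and the trans-lactone pre-fold the chain, and the strongly exergonic change of an ynol ether into a conjugated ester pays for the ring strain.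

Step 15
Reactants: 26 bis-silyl ether
Product: 27 8-alcohol (9-OTBS)
Conditions: PPTS, MeOH–CH2Cl2, 0 °C
Reagents that add atoms: none
Why: Acid-catalysed methanolysis distinguishes the triethylsilyl ether from the bulkier TBS ether, and no base touches the Michael acceptor.

Step 16
Reactants: 28 angelic acid ((Z)-2-methylbut-2-enoic acid)
Product: 29 (Z)-2-methylbut-2-en-1-ol
Conditions: LiAlH4, Et2O, 0 °C
Reagents that add atoms: none
Why: Hydride reduction of the acid proceeds without change of the alkene geometry.

Step 17
Reactants: 29 (Z)-2-methylbut-2-en-1-ol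
Product: 30 [(2R,3S)-2,3-dimethyloxiran-2-yl]methanol
Conditions: Ti(OiPr)4, D-(−)-DET, t-BuOOH, 4 Å sieves, CH2Cl2, −20 °C
Reagents that add atoms: tert-butyl hydroperoxide, CC(C)(C)OO
Why: In the Sharpless asymmetric epoxidation, D-(−)-tartrate gives the 2R epoxy alcohol, and the Z-alkene fixes CH2OH cis to the C3 methyl group.

Step 18
Reactants: 30 epoxy alcohol
Product: 31 (2S,3S)-2,3-dimethyloxirane-2-carboxylic acid
Conditions: TEMPO (cat.), PhI(OAc)2, MeCN–H2O, rt
Reagents that add atoms: water, O
Why: Oxoammonium oxidation runs through the aldehyde hydrate and leaves the epoxide intact; the descriptor at C2 changes only because of the CIP priorities.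

Step 19
Reactants: 31 epoxy acid; 27 8-alcohol
Product: 33 8-O-[(2S,3S)-epoxyangeloyl] 9-O-TBS ester, via mixed anhydride 32 (not isolated)
Conditions: 2,4,6-Cl3C6H2COCl, Et3N, toluene, rt; 27, DMAP, rt
Reagents that add atoms: none
Why: In the Yamaguchi esterification, DMAP attacks the aliphatic carbonyl of 32 because the aroyl carbonyl is shielded by its two ortho chlorines; the acid has no α-hydrogen, so no epimerisation is possible.

Step 20
Reactants: 33 silyl ether
Product: 34 9-alcohol
Conditions: HF·pyridine, pyridine–THF, 0 °C to rt
Reagents that add atoms: none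
Why: Buffered, slightly acidic fluoride removes the TBS group and avoids the base-induced acyl shift from O8 to O9, and the electron-poor epoxy ester should resist it.

Step 21
Reactants: 35 (R)-4-benzyl-3-propionyloxazolidin-2-one; 36 acetaldehyde
Product: 38 syn-aldol adduct (2′R,3′S), via Z-boron enolate 37 (not isolated)
Conditions: Bu2BOTf, Et3N, CH2Cl2, 0 °C; 36, −78 to 0 °C; H2O2, MeOH, pH 7 buffer
Reagents that add atoms: none
Why: In the Evans syn-aldol reaction, the Z-boron enolate reacts through a chair transition state on the face away from the benzyl group, and the (R)-auxiliary gives 2R,3S.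

Step 22
Reactants: 38 aldol adduct
Product: 39 3′-O-triethylsilyl ether of 38
Conditions: Et3SiCl, imidazole, DMF, 0 °C
Reagents that add atoms: chlorotriethylsilane, CC[Si](Cl)(CC)CC
Why: Silylation blocks retro-aldol reaction and self-acylation, and the group can later leave under very mild acid.

Step 23
Reactants: 39 silylated imide
Product: 40 (2R,3S)-2-methyl-3-(triethylsilyloxy)butanoic acid
Conditions: LiOH, H2O2, THF–H2O, 0 °C; Na2SO3; dilute HCl to pH 4
Reagents that add atoms: hydrogen peroxide, OO
Why: Hydroperoxide attacks the exocyclic carbonyl selectively, so the auxiliary is released without epimerisation at C2′.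

Step 24
Reactants: 40 silyloxy acid; 34 9-alcohol
Product: 42 fully acylated 3′-O-TES ether, via mixed anhydride 41 (not isolated)
Conditions: 2,4,6-Cl3C6H2COCl, Et3N, toluene, rt; 34, DMAP, 0 °C to rt
Reagents that add atoms: none
Why: Yamaguchi esterification of the allylic 9-OH; the low temperature and the short contact with DMAP should limit α-epimerisation and β-elimination of the acyl donor.

Step 25
Reactants: 42 silyl ether
Product: 43 target CNP0135583.1
Conditions: HF·pyridine, pyridine–THF, 0 °C
Reagents that add atoms: none
Why: Removal of the secondary triethylsilyl ether under buffered fluoride touches no stereocentre and none of the epoxide, the esters or the Michael acceptor.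

## Compound list

1 | but-2-yn-1-ol | CC#CCO | starting material
2 | sodium cyclic alkenylalanate | CC1=CCO[Al-]1(OCCOC)OCCOC.[Na+] | intermediate
3 | (Z)-3-iodobut-2-en-1-ol | C/C(I)=C/CO | intermediate
4 | 3,3-dimethoxyprop-1-ene | C=CC(OC)OC | starting material
5 | B-(3,3-dimethoxypropyl)-9-BBN | COC(OC)CCB1C2CCCC1CCC2 | intermediate
6 | (Z)-6,6-dimethoxy-3-methylhex-2-en-1-ol | OC/C=C(/C)CCC(OC)OC | intermediate
7 | (Z)-6,6-dimethoxy-3-methylhex-2-enal | O=C/C=C(/C)CCC(OC)OC | intermediate
8 | prop-2-yn-1-ol | C#CCO | starting material
9 | triethyl(prop-2-yn-1-yloxy)silane | C#CCO[Si](CC)(CC)CC | intermediate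
10 | (E)-alkenylzirconocene chloride | Cl[Zr](/C=C/CO[Si](CC)(CC)CC)(C1C=CC=C1)C1C=CC=C1 | intermediate
11 | (E)-alkenyl(methyl)zinc | C[Zn]/C=C/CO[Si](CC)(CC)CC | intermediate
12 | racemic (2E,5Z)-9,9-dimethoxy-6-methyl-1-(triethylsilyloxy)nona-2,5-dien-4-ol | OC(/C=C(/C)CCC(OC)OC)/C=C/CO[Si](CC)(CC)CC | intermediate
13 | (6R,7R,8R)-erythro epoxy alcohol | O[C@H](/C=C(/C)CCC(OC)OC)[C@H]1O[C@@H]1CO[Si](CC)(CC)CC | intermediate
14 | diethylphosphonoacetic acid | CCOP(=O)(OCC)CC(=O)O | starting material
15 | O6-diethylphosphonoacetate of 13 | CCOP(=O)(OCC)CC(=O)O[C@H](/C=C(/C)CCC(OC)OC)[C@H]1O[C@@H]1CO[Si](CC)(CC)CC | intermediate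
16 | trans-α-phosphono lactone, 8-OH, 9-OTES | CCOP(=O)(OCC)C1C(=O)O[C@H](/C=C(/C)CCC(OC)OC)[C@H]1[C@H](O)CO[Si](CC)(CC)CC | intermediate
17 | 8,9-bis-TES ether | CCOP(=O)(OCC)C1C(=O)O[C@H](/C=C(/C)CCC(OC)OC)[C@H]1[C@H](O[Si](CC)(CC)CC)CO[Si](CC)(CC)CC | intermediate
18 | C9 aldehyde | CCOP(=O)(OCC)C1C(=O)O[C@H](/C=C(/C)CCC(OC)OC)[C@H]1[C@H](O[Si](CC)(CC)CC)C=O | intermediate
19 | 2-chloro-1,1-dimethoxyethane | ClCC(OC)OC | starting material
20 | lithium methoxyacetylide | [Li]C#COC | intermediate
21 | 8,9-anti propargylic alcohol with methoxyalkyne | CCOP(=O)(OCC)C1C(=O)O[C@H](/C=C(/C)CCC(OC)OC)[C@H]1[C@H](O[Si](CC)(CC)CC)[C@H](O)C#COC | intermediate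
22 | 9-O-TBS ether of 21 | CCOP(=O)(OCC)C1C(=O)O[C@H](/C=C(/C)CCC(OC)OC)[C@H]1[C@H](O[Si](CC)(CC)CC)[C@H](O[Si](C)(C)C(C)(C)C)C#COC | intermediate
23 | α-methylene lactone seco precursor | C=C1C(=O)O[C@H](/C=C(/C)CCC(OC)OC)[C@H]1[C@H](O[Si](CC)(CC)CC)[C@H](O[Si](C)(C)C(C)(C)C)C#COC | intermediate
24 | C1 oxocarbenium ion | C=C1C(=O)O[C@H](/C=C(/C)CCC=[O+]C)[C@H]1[C@H](O[Si](CC)(CC)CC)[C@H](O[Si](C)(C)C(C)(C)C)C#COC | intermediate
25 | ring-fused 2-methoxyoxetenium ion (C1 transient, unassigned) | C=C1C(=O)O[C@@H]2/C=C(/C)CCC3[O+](C)C(OC)=C3[C@@H](O[Si](C)(C)C(C)(C)C)[C@@H](O[Si](CC)(CC)CC)[C@@H]12 | intermediate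
26 | ten-membered methyl ester, 8-OTES, 9-OTBS | C=C1C(=O)O[C@@H]2/C=C(/C)CC/C=C(/C(=O)OC)[C@@H](O[Si](C)(C)C(C)(C)C)[C@@H](O[Si](CC)(CC)CC)[C@@H]12 | intermediate
27 | 8-alcohol, 9-OTBS | C=C1C(=O)O[C@@H]2/C=C(/C)CC/C=C(/C(=O)OC)[C@@H](O[Si](C)(C)C(C)(C)C)[C@@H](O)[C@@H]12 | intermediate
28 | angelic acid | C/C=C(/C)C(=O)O | starting material
29 | (Z)-2-methylbut-2-en-1-ol | C/C=C(/C)CO | intermediate
30 | [(2R,3S)-2,3-dimethyloxiran-2-yl]methanol | OC[C@@]1(C)O[C@H]1C | intermediate
31 | (2S,3S)-2,3-dimethyloxirane-2-carboxylic acid | OC(=O)[C@@]1(C)O[C@H]1C | intermediate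
32 | epoxyangelic 2,4,6-trichlorobenzoic anhydride | O=C(OC(=O)[C@@]1(C)O[C@H]1C)c1c(Cl)cc(Cl)cc1Cl | intermediate
33 | 8-O-epoxyangelate, 9-OTBS | C=C1C(=O)O[C@@H]2/C=C(/C)CC/C=C(/C(=O)OC)[C@@H](O[Si](C)(C)C(C)(C)C)[C@@H](OC(=O)[C@@]3(C)O[C@H]3C)[C@@H]12 | intermediate
34 | 8-O-epoxyangelate, 9-OH | C=C1C(=O)O[C@@H]2/C=C(/C)CC/C=C(/C(=O)OC)[C@@H](O)[C@@H](OC(=O)[C@@]3(C)O[C@H]3C)[C@@H]12 | intermediate
35 | (R)-4-benzyl-3-propionyloxazolidin-2-one | CCC(=O)N1[C@H](Cc2ccccc2)COC1=O | starting material
36 | acetaldehyde | CC=O | starting material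
37 | Z-dibutylboron enolate of 35 | C/C=C(\OB(CCCC)CCCC)N1[C@H](Cc2ccccc2)COC1=O | intermediate
38 | syn-aldol imide (2′R,3′S) | O=C1OC[C@@H](Cc2ccccc2)N1C(=O)[C@H](C)[C@H](C)O | intermediate
39 | 3′-O-TES aldol imide | O=C1OC[C@@H](Cc2ccccc2)N1C(=O)[C@H](C)[C@H](C)O[Si](CC)(CC)CC | intermediate
40 | (2R,3S)-2-methyl-3-(triethylsilyloxy)butanoic acid | OC(=O)[C@H](C)[C@H](C)O[Si](CC)(CC)CC | intermediate
41 | silyloxybutanoic 2,4,6-trichlorobenzoic anhydride | O=C(OC(=O)[C@H](C)[C@H](C)O[Si](CC)(CC)CC)c1c(Cl)cc(Cl)cc1Cl | intermediate
42 | 3′-O-TES ether of the target | C=C1C(=O)O[C@@H]2/C=C(/C)CC/C=C(/C(=O)OC)[C@@H](OC(=O)[C@H](C)[C@H](C)O[Si](CC)(CC)CC)[C@@H](OC(=O)[C@@]3(C)O[C@H]3C)[C@@H]12 | intermediate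
43 | CNP0135583.1 | C=C1C(=O)O[C@@H]2/C=C(/C)CC/C=C(/C(=O)OC)[C@@H](OC(=O)[C@H](C)[C@H](C)O)[C@@H](OC(=O)[C@@]3(C)O[C@H]3C)[C@@H]12 | target

## Count and least certain steps

The route has 25 steps in total. The longest linear sequence has 18 steps (steps 1–3, 5–15, 19, 20, 24 and 25).

**Step 14 (key step, carries the label).** The ten-membered closure may be slower than several side processes:
- dimerisation;
- ionisation at the propargylic C9 with loss of O9;
- capture of the ketenium carbon by O8 with desilylation;
- hydration of the ynol ether by traces of water.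

The fallback uses known chemistry, sets out from 18 and comes back at 26. A Morita–Baylis–Hillman reaction with methyl acrylate (DABCO) gives the α-methylene-β-hydroxy ester F1, and silylation gives the TBS ether F2. Horner–Wadsworth–Emmons methylenation gives the bis-methylene compound F3. Acetal hydrolysis (LiBF4, wet MeCN) gives the aldehyde F4, and Zn/CH2I2/TiCl4 methylenation gives the terminal alkene F5. Ring-closing metathesis with the second-generation Hoveyda–Grubbs catalyst then closes C1=C10.

**Step 8.** The stabilised carbanion may open the disubstituted epoxide too slowly. Heating could then bring phosphoryl migration to O8 with cyclopropane formation, or attack at the distal carbon. The fallback changes from a polar to a radical ring closure, sets out from 13 and comes back at 23. Esterification with propiolic acid gives the propiolate F6. Cp2TiCl (made from Cp2TiCl2 and zinc) opens the epoxide reductively, and the C7 radical closes 5-exo-dig to the α-methylene lactone alcohol F7. Silylation gives the bis-TES ether F8 and Swern oxidation gives the aldehyde F9. Addition of 20 gives the propargylic alcohol F10, and TBS protection gives 23.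

**Step 6.** The two alkenes that flank C6, or the two enantiomers, may be discriminated incompletely, and half of the material is not used. The fallback sets C6 by catalysis first, sets out from 7 and 9 and comes back at 13. Enantioselective addition of the alkenylzinc reagent in the presence of (−)-3-exo-morpholinoisoborneol gives the (S)-dienol F11. This is then epoxidised with the same titanium–tartrate system, now as a matched, purely diastereoselective reaction.

**Step 11.** Facial selectivity at the aldehyde may be poor, and the excess amide base may epimerise C8. The fallback replaces substrate control by reagent control, sets out from 19 and 18 and comes back at 21. The acetal 19 is converted with NaNH2 in liquid ammonia into isolated methoxyacetylene F12. This is added as its zinc acetylide (Et2Zn, Ti(OiPr)4 and the BINOL enantiomer that reinforces Felkin–Anh attack) under nearly neutral conditions.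

## Further compounds

F1 | step 14 | Morita–Baylis–Hillman adduct of 18 | CCOP(=O)(OCC)C1C(=O)O[C@H](/C=C(/C)CCC(OC)OC)[C@H]1[C@H](O[Si](CC)(CC)CC)[C@H](O)C(=C)C(=O)OC
F2 | step 14 | 9-O-TBS ether of F1 | CCOP(=O)(OCC)C1C(=O)O[C@H](/C=C(/C)CCC(OC)OC)[C@H]1[C@H](O[Si](CC)(CC)CC)[C@H](O[Si](C)(C)C(C)(C)C)C(=C)C(=O)OC
F3 | step 14 | α-methylene lactone acrylate acetal | C=C1C(=O)O[C@H](/C=C(/C)CCC(OC)OC)[C@H]1[C@H](O[Si](CC)(CC)CC)[C@H](O[Si](C)(C)C(C)(C)C)C(=C)C(=O)OC
F4 | step 14 | C1 aldehyde | C=C1C(=O)O[C@H](/C=C(/C)CCC=O)[C@H]1[C@H](O[Si](CC)(CC)CC)[C@H](O[Si](C)(C)C(C)(C)C)C(=C)C(=O)OC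
F5 | step 14 | terminal alkene for ring-closing metathesis | C=C1C(=O)O[C@H](/C=C(/C)CCC=C)[C@H]1[C@H](O[Si](CC)(CC)CC)[C@H](O[Si](C)(C)C(C)(C)C)C(=C)C(=O)OC
F6 | step 8 | O6-propiolate of 13 | C#CC(=O)O[C@H](/C=C(/C)CCC(OC)OC)[C@H]1O[C@@H]1CO[Si](CC)(CC)CC
F7 | step 8 | α-methylene lactone, 8-OH, 9-OTES | C=C1C(=O)O[C@H](/C=C(/C)CCC(OC)OC)[C@H]1[C@H](O)CO[Si](CC)(CC)CC
F8 | step 8 | α-methylene lactone, 8,9-bis-TES | C=C1C(=O)O[C@H](/C=C(/C)CCC(OC)OC)[C@H]1[C@H](O[Si](CC)(CC)CC)CO[Si](CC)(CC)CC
F9 | step 8 | α-methylene lactone C9 aldehyde | C=C1C(=O)O[C@H](/C=C(/C)CCC(OC)OC)[C@H]1[C@H](O[Si](CC)(CC)CC)C=O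
F10 | step 8 | α-methylene lactone propargylic alcohol | C=C1C(=O)O[C@H](/C=C(/C)CCC(OC)OC)[C@H]1[C@H](O[Si](CC)(CC)CC)[C@H](O)C#COC
F11 | step 6 | (S)-enantiomer of 12 | O[C@H](/C=C(/C)CCC(OC)OC)/C=C/CO[Si](CC)(CC)CC
F12 | step 11 | methoxyacetylene | C#COC
A1 | alternative 1 | seco bromo-enal for C6–C7 allylation | O=C/C=C(/C)CC/C=C(/C(=O)OC)[C@@H](O[Si](C)(C)C(C)(C)C)[C@@H](O[Si](CC)(CC)CC)/C=C(\CBr)C(=O)OC
A2 | alternative 2 | tetraene for metathesis at C4=C5 | C=C1C(=O)O[C@H](C=C)[C@H]1[C@H](O[Si](CC)(CC)CC)[C@H](O[Si](C)(C)C(C)(C)C)/C(C(=O)OC)=C\CCC(C)=C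
A3 | alternative 3 | 1-vinyl-2-isopropenylcyclohexanol (ring C5–C10) | C=C[C@]1(O)[C@@H](O[Si](C)(C)C(C)(C)C)[C@@H](O[Si](C)(C)C(C)(C)C)[C@@H](C(C)=C)[C@H](O[Si](C)(C)C(C)(C)C)[C@H]1C(C)=C
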